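The γ-lactone (ring atoms O1, C2, C3, C4, C5) is disconnected at both of its C–O bonds, C5–O1 and O1–C2, back to an open-chain pent-4-enoate whose only stereocentre is C3. The veratroyloxy oxygen on C3 and O1 on C5 stand in a 1,3-relationship across C4. When the C5=C6 alkene is activated by iodine, the carbonyl oxygen of that ester is therefore transferred to C5 by way of a six-membered dioxanylium ion. Hydrolysis and lactonisation then close the five-membered ring, set C5 trans to C3 and leave a C6 iodide for attaching the phenyl group. The precursor is methyl (R)-2-(3,4-dimethoxybenzoyloxy)pent-4-enoate, reached in two steps from methyl (R)-glycidate.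

Key step: step 3

Remark on numbering: all compounds carry the lactone numbering (O1, C2 carbonyl, C3 bearing the veratrate, C4, C5, exocyclic C6); the target is the trans (3R,5R) isomer.

Step 1
Reactants: 1 methyl (R)-glycidate; 2 vinylmagnesium bromide
Product: 4 methyl (R)-2-hydroxypent-4-enoate, via bromomagnesium alkoxide 3 (not isolated)
Conditions: 2 (1.5 equiv), CuI (10 mol%), THF, −78 to −40 °C; then sat. aq NH4Cl
Reagents that add atoms: none
Why: Copper-catalysed SN2 opening of a terminal epoxide by a vinyl Grignard reagent (organocuprate addition) takes place at the unsubstituted epoxide carbon at low temperature faster than attack on the ester, and since no bond to the stereocentre is broken the R configuration of 1 is carried into 4.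

Step 2
Reactants: 4 methyl (R)-2-hydroxypent-4-enoate; 5 3,4-dimethoxybenzoyl chloride
Product: 6 methyl (R)-2-(3,4-dimethoxybenzoyloxy)pent-4-enoate
Conditions: 5 (1.2 equiv), pyridine (2 equiv), DMAP (5 mol%), CH2Cl2, 0 °C to rt
Reagents that add atoms: none
Why: DMAP-catalysed O-acylation of a secondary alcohol with an acid chloride (nucleophilic acyl substitution) is routine, and the mild pyridine base at 0 °C should leave the alpha stereocentre and the alkene untouched.

Step 3
Reactants: 6 methyl (R)-2-(3,4-dimethoxybenzoyloxy)pent-4-enoate
Product: 10 (3R,5S)-5-(iodomethyl)-2-oxotetrahydrofuran-3-yl 3,4-dimethoxybenzoate, via dioxanylium cation 7 (not isolated), via cyclic orthoacid 8 (not isolated), via iodohydrin ester 9 (not isolated)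
Conditions: NIS (1.2 equiv), H2O (5 equiv), MeCN, −20 to 0 °C, dark; aq Na2S2O3 wash; then CSA (10 mol%), CH2Cl2, rt
Reagents that add atoms: N-iodosuccinimide, O=C1CCC(=O)N1I; water, O
Why: N-Iodosuccinimide transfers I+ to the C5=C6 alkene, the aroyl carbonyl oxygen opens the iodonium ion at C5 to give the aryl-stabilised dioxanylium ion 7, the limited water adds to its cationic carbon to give orthoacid 8, which breaks down to iodohydrin ester 9, and under the acid catalyst the C5 hydroxyl displaces methanol from the ester to give 10. The closest known reaction type is halocyclisation with neighbouring-group participation of a homoallylic ester or carbonate (iodocarbonate cyclisation, Woodward–Prévost hydrolysis of an acyloxonium ion), followed by ordinary acid-catalysed lactonisation of a gamma-hydroxy ester. The transient six-membered ring closes 6-exo on the iodonium ion, and the lactone ring, the only ring kept, closes by 5-exo-trig acyl substitution at C2. The new C5 stereocentre is controlled by the C3 stereocentre through a chair-like transition state in which CO2Me and the forming CH2I group are both equatorial, giving the cis-4,6-disubstituted cation; because the oxygen on C3 is a ring atom in 7 but a substituent in 10, this cis relationship becomes trans in the lactone, which is 5S for the iodide. The step needs the veratrate carbonyl to outcompete the methyl ester carbonyl and water for the iodonium ion and needs Markovnikov opening at C5: the electron-rich dimethoxyphenyl ring raises the basicity of the aroyl oxygen, the alpha-acyloxy group lowers that of the methyl ester, only a few equivalents of water are present, and the terminal alkene directs the nucleophile to its internal carbon. Breakdown of 8 toward the other oxygen is reversible under the acid, whereas breakdown that frees the C5 hydroxyl is drained by lactonisation, so the material should converge on 10; the methyl ester is kept because it is the least nucleophilic simple carboxyl derivative that still lactonises readily.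

Step 4
Reactants: 10 (3R,5S)-5-(iodomethyl)-2-oxotetrahydrofuran-3-yl 3,4-dimethoxybenzoate; 11 bromobenzene
Product: 12 Trichoderolide F, (3R,5R)-5-benzyl-2-oxotetrahydrofuran-3-yl 3,4-dimethoxybenzoate
Conditions: 11 (2 equiv), [Ir(dF(CF3)ppy)2(dtbbpy)]PF6 (1 mol%), NiCl2(dme) (5 mol%), 4,4'-di-tert-butyl-2,2'-bipyridine (5 mol%), (Me3Si)3SiH (1.2 equiv), Na2CO3 (2 equiv), DME, blue LED (450 nm), rt
Reagents that add atoms: none
Why: In this silyl-radical-mediated nickel/photoredox cross-electrophile coupling the silyl radical abstracts iodine from C6 far faster than bromine from 11, the primary C6 radical is captured by the phenylnickel species formed by oxidative addition of 11 and reductive elimination forms the C6–phenyl bond, while the absence of zinc metal avoids reductive fragmentation of the beta-acyloxy iodide and neither C3 nor C5 is touched (the C5 descriptor changes from S to R only because the priority of C6 drops).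

Compound list
1 | methyl (R)-glycidate (methyl (R)-oxirane-2-carboxylate) | COC(=O)[C@H]1CO1 | starting material
2 | vinylmagnesium bromide | C=C[Mg]Br | starting material
3 | bromomagnesium alkoxide of methyl (R)-2-hydroxypent-4-enoate | C=CC[C@@H](O[Mg]Br)C(=O)OC | intermediate
4 | methyl (R)-2-hydroxypent-4-enoate | C=CC[C@@H](O)C(=O)OC | intermediate
5 | 3,4-dimethoxybenzoyl chloride | COc1ccc(C(Cl)=O)cc1OC | starting material
6 | methyl (R)-2-(3,4-dimethoxybenzoyloxy)pent-4-enoate | COc1ccc(C(=O)O[C@@H](C(=O)OC)CC=C)cc1OC | intermediate
7 | (4R,6S)-2-(3,4-dimethoxyphenyl)-6-(iodomethyl)-4-(methoxycarbonyl)-1,3-dioxan-2-ylium (cis) | COc1ccc(C2=[O+][C@H](CI)C[C@H](C(=O)OC)O2)cc1OC | intermediate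
8 | methyl (4R,6S)-2-(3,4-dimethoxyphenyl)-2-hydroxy-6-(iodomethyl)-1,3-dioxane-4-carboxylate (orthoacid, configuration at C2 of the dioxane open) | COc1ccc(C2(O)O[C@H](CI)C[C@H](C(=O)OC)O2)cc1OC | intermediate
9 | methyl (2R,4S)-2-(3,4-dimethoxybenzoyloxy)-4-hydroxy-5-iodopentanoate | COc1ccc(C(=O)O[C@@H](C(=O)OC)C[C@H](O)CI)cc1OC | intermediate
10 | (3R,5S)-5-(iodomethyl)-2-oxotetrahydrofuran-3-yl 3,4-dimethoxybenzoate (trans) | COc1ccc(C(=O)O[C@@H]2C[C@@H](CI)OC2=O)cc1OC | intermediate
11 | bromobenzene | Brc1ccccc1 | starting material
12 | Trichoderolide F, (3R,5R)-5-benzyl-2-oxotetrahydrofuran-3-yl 3,4-dimethoxybenzoate (trans) | COc1ccc(C(=O)O[C@@H]2C[C@@H](Cc3ccccc3)OC2=O)cc1OC | target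

Total step count: 4
Longest linear sequence: 4 steps (1 to 12)

Steps most likely to fail

Step 3. The iodonium ion may be captured by the methyl ester carbonyl or by water instead of the veratrate carbonyl, so that the 1,3-relay is bypassed and facial selectivity at C5 is lost, or the acyl return and lactonisation may stall. The fallback sets out from 4 and comes back to the route at 10, closing the ring by iodolactonisation of a tertiary amide. Aminolysis of 4 with dimethylamine (MeOH, rt) should give (R)-2-hydroxy-N,N-dimethylpent-4-enamide F1. Treatment with I2 in THF–H2O at rt cyclises the amide oxygen onto the iodonium ion. In the resulting iminium ether, allylic A(1,3) strain against the N-methyl group is expected to favour the trans arrangement, and hydrolysis releases (3R,5S)-3-hydroxy-5-(iodomethyl)dihydrofuran-2(3H)-one F2. Acylation of F2 with 5 (pyridine, DMAP, CH2Cl2, 0 °C) then gives 10.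

Step 4. Hydrogen transfer from the silane to the C6 radical (hydrodeiodination) or slow capture of that radical by nickel may outrun C–C bond formation. The fallback sets out from 10 and comes back at 12. It replaces the reductive union of two electrophiles by a redox-neutral Negishi coupling with a preformed aryl nucleophile: purchased phenylzinc bromide, NiCl2(dme) (10 mol%) and 4,4',4''-tri-tert-butyl-2,2':6',2''-terpyridine in DMA–THF at rt. This is the ligand class under which acylated glycosyl halides are arylated with the beta-acyloxy group intact, and no zinc metal is present. This path makes no new compound (F0).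

Step 1. Addition of the Grignard reagent to the ester carbonyl, or opening of the epoxide by bromide, may compete with copper-mediated C–C bond formation at the epoxide CH2. The fallback sets out from 1 and comes back at 4, and removes the electrophilic ester during the opening. Saponification of 1 (LiOH, THF–H2O, 0 °C) should give lithium (R)-oxirane-2-carboxylate F3. Opening of the dried salt with 2 and CuI (10 mol%) in THF at −30 °C, followed by aq HCl, should give (R)-2-hydroxypent-4-enoic acid F4. Fischer esterification (MeOH, cat. H2SO4, rt) returns 4.

Further compounds
F1 | step 3 | (R)-2-hydroxy-N,N-dimethylpent-4-enamide | C=CC[C@@H](O)C(=O)N(C)C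
F2 | step 3 | (3R,5S)-3-hydroxy-5-(iodomethyl)dihydrofuran-2(3H)-one | O[C@@H]1C[C@@H](CI)OC1=O
F0 | step 4 | none | none
F3 | step 1 | lithium (R)-oxirane-2-carboxylate | [Li+].[O-]C(=O)[C@H]1CO1
F4 | step 1 | (R)-2-hydroxypent-4-enoic acid | C=CC[C@@H](O)C(=O)O
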